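## Retrosynthetic overview

1. Target 14 is the unsymmetrical diester of an achiral aryl triol. It is traced back through isobutyrylation of diol ester 12 and hydride opening of aryl lactone 10 to hydroxymethyl lactone 8 and (R)-2-methylbutanoic acid 9, which brings its own stereocentre.
2. Key disconnection: the aryl O–C(=O) bond of the benzofuran-2(3H)-one ring of 8, leading to the prochiral triol 5 by mediated anodic oxidation of one of its two enantiotopic CH2OH groups.
3. Structural feature used: the benzylic carbinol carbon carrying two identical CH2OH arms is ortho to the phenolic oxygen. That oxygen, the two aromatic carbons between, the carbinol carbon and either CH2 carbon can form a five-membered ring, so the oxidised arm is locked as the lactone carbonyl and the other stays CH2OH.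
4. Triol 5 comes from the aryl–C bond between the ortho-lithiated phenoxide of 1 and the carbonyl carbon of dioxanone 2, followed by acetonide hydrolysis.
5. Ring order: the benzene ring is bought; the furanone ring is the only ring formed (step 3) and is opened again in step 5.

Key step: step 3

Assumption: the antipode of the nitroxyl mediator that favours (R)-8 cannot be derived from a model and is to be assigned in a small-scale trial; both antipodes are accessible, and the route is written for the one that gives (R)-8.

## Route

Step 1
Reactants: 1 2-bromo-5-methylphenol; 2 2,2-dimethyl-1,3-dioxan-5-one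
Product: 4 5-(2-hydroxy-4-methylphenyl)-2,2-dimethyl-1,3-dioxan-5-ol, via sodium 2-lithio-5-methylphenolate 3 (not isolated)
Conditions: NaH (1.05 equiv), THF, 0 °C; t-BuLi (2.0 equiv), −78 °C; 2, −78 → 0 °C; aq. NH4Cl
Reagents that add atoms: none
Why: Phenoxide formation and bromine–lithium exchange should give the ortho-lithiated phenoxide, whose 1,2-addition to the ketone (organolithium carbonyl addition) builds the achiral tertiary benzylic carbinol, so no stereocontrol is needed.

Step 2
Reactants: 4 5-(2-hydroxy-4-methylphenyl)-2,2-dimethyl-1,3-dioxan-5-ol
Product: 5 2-(2-hydroxy-4-methylphenyl)propane-1,2,3-triol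
Conditions: AcOH/H2O (4:1), 40 °C
Reagents that add atoms: none
Why: Acid-catalysed acetal hydrolysis frees the 1,3-diol, and the tertiary benzylic hydroxyl should survive the mild acid because its two β-oxygen substituents disfavour ionisation at that carbon.

Step 3
Reactants: 5 2-(2-hydroxy-4-methylphenyl)propane-1,2,3-triol
Product: 8 (3R)-3-hydroxy-3-(hydroxymethyl)-6-methyl-1-benzofuran-2(3H)-one, via hydroxy aldehyde 6 (not isolated), via lactol 7 (not isolated)
Conditions: enantiopure 3,3,5,5-tetramethyl-dinaphtho[2,1-c:1',2'-e]azepine N-oxyl (10 mol %), 2,6-lutidine (3 equiv), n-Bu4NBF4 (0.1 M), MeCN, carbon felt anode, Pt cathode, undivided cell, anode held at the nitroxyl/oxoammonium wave, 0 °C, 4 F/mol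
Reagents that add atoms: none
Why: Proposed new method: the anode should convert the enantiopure nitroxyl into its oxoammonium ion at a potential below that of the un-ionised phenol, and this cation removes hydride from one of the two enantiotopic CH2OH groups of 5 (the tertiary hydroxyl has no carbinol hydrogen) to give aldehyde 6. The ortho phenol oxygen then adds to the aldehyde carbon by 5-exo-trig closure to lactol 7, which forms the aryl O–C bond of the five-membered ring, and a second mediated two-electron oxidation of the lactol C–H gives lactone 8 while the cathode reduces lutidinium protons to H2. The closest known reactions are the nitroxyl-mediated anodic oxidation of diols to lactones and the oxidative desymmetrization of meso diols with chiral nitroxyl mediators. The carbinol carbon becomes a stereocentre only through the choice between the two CH2OH arms; that choice is made in the hydride-transfer step within diastereomeric alkoxide–oxoammonium adducts and is therefore controlled by the axially chiral backbone of the mediator. The step needs selectivity for CH2OH over the electron-rich ring and over the second arm: the substrate secures it by trapping the aldehyde at once through the adjacent phenol (before retro-aldol loss of formaldehyde) and by the lower reactivity of the CH2OH left next to the electron-poor lactone carbonyl, supported by the weak base, the low mediator loading and the limited charge.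

Step 4
Reactants: 8 (3R)-3-hydroxy-3-(hydroxymethyl)-6-methyl-1-benzofuran-2(3H)-one; 9 (R)-2-methylbutanoic acid
Product: 10 [(3R)-3-hydroxy-6-methyl-2-oxo-2,3-dihydro-1-benzofuran-3-yl]methyl (2R)-2-methylbutanoate
Conditions: DIC (1.1 equiv), DMAP (5 mol %), CH2Cl2, 0 °C
Reagents that add atoms: none
Why: Steglich esterification should acylate the unhindered primary hydroxyl in preference to the tertiary α-hydroxyl while the phenol is still masked in the lactone, and the low DMAP loading at 0 °C guards against epimerisation of the acid α-carbon and base-induced retro-aldol loss of formaldehyde.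

Step 5
Reactants: 10 [(3R)-3-hydroxy-6-methyl-2-oxo-2,3-dihydro-1-benzofuran-3-yl]methyl (2R)-2-methylbutanoate
Product: 12 (2S)-2,3-dihydroxy-2-(2-hydroxy-4-methylphenyl)propyl (2R)-2-methylbutanoate, via lactol ester 11 (not isolated)
Conditions: NaBH4 (1.0 equiv), THF/MeOH (10:1), −20 °C; AcOH quench at −20 °C
Reagents that add atoms: none
Why: Chemoselective borohydride reduction should attack the aryl lactone carbonyl, activated by the phenoxide leaving group and the α-hydroxyl, far faster than the α-branched alkyl ester and pass through the lactol to the primary alcohol and free phenol, while the low temperature and cold acid quench are meant to suppress acyl shift between the two primary oxygens; the carbinol configuration is not touched (the descriptor changes from R to S only through the priority change).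

Step 6
Reactants: 12 (2S)-2,3-dihydroxy-2-(2-hydroxy-4-methylphenyl)propyl (2R)-2-methylbutanoate; 13 isobutyric anhydride
Product: 14 (2S)-2-hydroxy-2-(2-hydroxy-4-methylphenyl)-3-[(2-methylpropanoyl)oxy]propyl (2R)-2-methylbutanoate
Conditions: Novozym 435 (immobilised Candida antarctica lipase B), 13 (1.5 equiv), dry MTBE, 30 °C
Reagents that add atoms: none
Why: Lipase-catalysed acyl transfer through the acyl-enzyme should esterify only the primary aliphatic hydroxyl, since phenolic and tertiary hydroxyls are not accepted as nucleophiles, and the base-free medium avoids acyl migration, so both stereocentres are carried through unchanged.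

## Compound list

1 | 2-bromo-5-methylphenol | Cc1ccc(Br)c(O)c1 | starting material
2 | 2,2-dimethyl-1,3-dioxan-5-one | CC1(C)OCC(=O)CO1 | starting material
3 | sodium 2-lithio-5-methylphenolate | Cc1ccc([Li])c([O-])c1.[Na+] | intermediate (not isolated)
4 | 5-(2-hydroxy-4-methylphenyl)-2,2-dimethyl-1,3-dioxan-5-ol | CC1(C)OCC(O)(CO1)c1ccc(C)cc1O | intermediate
5 | 2-(2-hydroxy-4-methylphenyl)propane-1,2,3-triol | OCC(O)(CO)c1ccc(C)cc1O | intermediate
6 | (2R)-2,3-dihydroxy-2-(2-hydroxy-4-methylphenyl)propanal | OC[C@@](O)(C=O)c1ccc(C)cc1O | intermediate (not isolated)
7 | (3R)-3-(hydroxymethyl)-6-methyl-2,3-dihydro-1-benzofuran-2,3-diol, both C2 epimers | OC[C@@]1(O)C(O)Oc2cc(C)ccc12 | intermediate (not isolated)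
8 | (3R)-3-hydroxy-3-(hydroxymethyl)-6-methyl-1-benzofuran-2(3H)-one | OC[C@@]1(O)C(=O)Oc2cc(C)ccc12 | intermediate
9 | (R)-2-methylbutanoic acid | CC[C@@H](C)C(=O)O | starting material
10 | [(3R)-3-hydroxy-6-methyl-2-oxo-2,3-dihydro-1-benzofuran-3-yl]methyl (2R)-2-methylbutanoate | CC[C@@H](C)C(=O)OC[C@@]1(O)C(=O)Oc2cc(C)ccc12 | intermediate
11 | [(3R)-2,3-dihydroxy-6-methyl-2,3-dihydro-1-benzofuran-3-yl]methyl (2R)-2-methylbutanoate, both C2 epimers | CC[C@@H](C)C(=O)OC[C@@]1(O)C(O)Oc2cc(C)ccc12 | intermediate (not isolated)
12 | (2S)-2,3-dihydroxy-2-(2-hydroxy-4-methylphenyl)propyl (2R)-2-methylbutanoate | CC[C@@H](C)C(=O)OC[C@@](O)(CO)c1ccc(C)cc1O | intermediate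
13 | isobutyric anhydride | CC(C)C(=O)OC(=O)C(C)C | starting material
14 | (2S)-2-hydroxy-2-(2-hydroxy-4-methylphenyl)-3-[(2-methylpropanoyl)oxy]propyl (2R)-2-methylbutanoate | CC[C@@H](C)C(=O)OC[C@@](O)(COC(=O)C(C)C)c1ccc(C)cc1O | target

## Step count and risks

Total step count: 6. Longest linear sequence: 6 steps (1 to 14).

Steps most likely to fail:

1. Step 3 (proposed new method). Hydride abstraction may discriminate the two enantiotopic CH2OH groups poorly, and electron transfer from the phenol ring to the oxoammonium ion or to the anode may outrun alcohol oxidation.
Fallback (known chemistry, no oxidation), setting out from 5 and coming back at 14, with steps 4 to 6 bypassed. A lipase screened for the required sense (Pseudomonas cepacia lipase or Novozym 435, isobutyric anhydride 13, MTBE, 25 °C) should acylate one enantiotopic CH2OH of 5 by enantiotopic-group-selective acyl transfer to give (2R)-2,3-dihydroxy-2-(2-hydroxy-4-methylphenyl)propyl 2-methylpropanoate F1. Acid 9 (2.2 equiv, DIC, DMAP, CH2Cl2, 0 °C) then esterifies the remaining CH2OH and the phenol to give (2S)-2-hydroxy-2-{4-methyl-2-[(2R)-2-methylbutanoyloxy]phenyl}-3-[(2-methylpropanoyl)oxy]propyl (2R)-2-methylbutanoate F2. Pyrrolidine in THF at 0 °C should cleave only the aryl ester by aminolysis and deliver 14.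

2. Step 5. The acyl group may shift between the two primary oxygens in the basic hydride medium, which would erode the configuration at the carbinol carbon, and hydride may also attack the alkyl ester. Because the (R)-acyl group makes the two carbinol epimers diastereomers, such erosion should be detectable and the epimer separable.
Fallback, setting out from 10 and coming back at 12. The external, base-generating hydride is replaced by a hydroxyl-directed reduction: BH3·SMe2 (THF, 0 °C) first turns the tertiary hydroxyl into an alkoxyborane, and catalytic NaBH4 starts intramolecular hydride delivery to the neighbouring lactone carbonyl. The isolated alkyl ester is not reached, and the product stays bound as a neutral boron chelate until methanolysis, so no free alkoxide is present to move the acyl group. No new isolable compound is made.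

3. Step 6. Enzymatic acylation of the neopentyl-type primary hydroxyl may be slow, and prolonged contact may lead to enzyme-mediated acyl scrambling of the existing ester.
Fallback, setting out from 12 and coming back at 14. Chemical acylation with isobutyric anhydride 13 (pyridine, DMAP, CH2Cl2, 0 °C) esterifies the primary hydroxyl and the phenol together to give (2S)-2-hydroxy-3-[(2-methylpropanoyl)oxy]-2-{4-methyl-2-[(2-methylpropanoyl)oxy]phenyl}propyl (2R)-2-methylbutanoate F3. Selective aminolysis of the more reactive aryl ester with pyrrolidine (THF, 0 °C) should then release the phenol and give 14.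

## Further compounds

F1 | step 3 | (2R)-2,3-dihydroxy-2-(2-hydroxy-4-methylphenyl)propyl 2-methylpropanoate | OC[C@@](O)(COC(=O)C(C)C)c1ccc(C)cc1O
F2 | step 3 | (2S)-2-hydroxy-2-{4-methyl-2-[(2R)-2-methylbutanoyloxy]phenyl}-3-[(2-methylpropanoyl)oxy]propyl (2R)-2-methylbutanoate | CC[C@@H](C)C(=O)OC[C@@](O)(COC(=O)C(C)C)c1ccc(C)cc1OC(=O)[C@H](C)CC
F0 | step 5 | none | none
F3 | step 6 | (2S)-2-hydroxy-3-[(2-methylpropanoyl)oxy]-2-{4-methyl-2-[(2-methylpropanoyl)oxy]phenyl}propyl (2R)-2-methylbutanoate | CC[C@@H](C)C(=O)OC[C@@](O)(COC(=O)C(C)C)c1ccc(C)cc1OC(=O)C(C)C
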